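The amounts frame the question: with reagent charged at 0.150 M, amber held less substrate than that, ochre about the same and violet more, and I wanted the target standing in each after 2.0 d.

| flask | substrate | reagent | remark | time |
|---|---|---|---|---|
| cedar | 0.026 M | 0.15 M | run made earlier |  |
| elm | 0.42 M | 0.15 M | run made earlier |  |
| amber | 0.050 M | 0.150 M |  | 2.0 d |
| ochre | 0.15 M | 0.150 M |  | 2.0 d |
| violet | 0.50 M | 0.150 M |  | 2.0 d |

| run | time / h | target / % |
|---|---|---|
| cedar | 1.50 | 35.9 |
| cedar | 5.00 | 31.7 |
| cedar | 8.00 | 26.4 |
| cedar | 12.0 | 22.4 |
| cedar | 20.0 | 15.4 |
| cedar | 25.0 | 11.4 |
| elm | 2.00 | 19.8 |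
| elm | 3.00 | 17.4 |
| elm | 5.00 | 15.4 |
| elm | 8.00 | 11.9 |
| elm | 15.0 | 7.4 |
| elm | 25.0 | 4.0 |

(standard deviation of a reading: 0.5 percentage points)

- steps thought possible: substrate + reagent <-> target; target -> over-reaction product; substrate + reagent <-> isomer of the product
- "hardly changes" means that all values lie within two and a half points (for a concentration: within two and a half percent of the largest)

- [target] at the end for amber, ochre, violet, in this order
- how the row runs (hardly changes / rises all the way / falls all the way / falls, then rises / rises, then falls)

I supposed that substrate and reagent settle quickly with target (a pre-equilibrium), so that target stays a fixed multiple of free substrate times free reagent, whatever the charge. The first cedar reading was 0.00933 M of target, and counting the remainder as free gave a multiple of 3.98 M⁻¹; the first elm reading, 0.0832 M, gave 3.69 M⁻¹. My objection was that target had already been draining, so part of what I called free was gone, taking reagent with it. The falling readings put that drain at 0.0511 h⁻¹ in cedar and 0.0668 h⁻¹ in elm, which I reckoned as a loss of about 7.16 × 10⁻⁴ M and 0.0111 M by those first readings. Taking these off lifted cedar to 4.18 M⁻¹ and elm to 4.58 M⁻¹, so I kept their mean as the holding quotient Q, target over free substrate times free reagent: 4.38 M⁻¹. A second objection I could not compute away: the isomer of the product went unread, and any of it present lowers the free amounts and raises Q. Still, target should follow that product, and a product suffers when either factor is small, so I expected the middle flask, ochre, to stand highest, though I committed to this rule and to no row of my own.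

The forecast gave 0.0023 M, 0.0064 M and 0.0026 M, a row that rises, then falls: “The middle charge therefore gives the most target after two days”.

The flasks gave 0.00266 M, 0.00724 M and 0.00552 M, a row that rises, then falls, with violet at twice the forecast.

    substrate + reagent ⇌ target (K = 5.50 M⁻¹, k = 0.0870 M⁻¹ min⁻¹)
    target → over-reaction product (k = 0.00140 min⁻¹)
    substrate + reagent ⇌ isomer of the product (K = 19.0 M⁻¹, k = 0.00440 M⁻¹ min⁻¹)

In amber the forward path to target began 20 times faster than the path to the isomer of the product, and target was made 5.63 times faster than used up at 0.0366 d, but by 2.00 d that ratio was 0.689, with 9.8% of the substrate left, where Q gives 0.00225 M of target against 0.00266 M. In violet, the reagent, here the limiting reagent, stood at 0.00302 M of free reagent beside 0.353 M of substrate, and Q on those amounts gives 0.00468 M of target against 0.00552 M.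

The numbers in the tables come from a simulation from invented constants; scatter was added.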